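**Retrosynthetic overview**
- The route rests on one feature: flavone carbons C2–C3–C4–C4a–C8a–C8–C7–C6–C5 form an unbranched chain with oxygen on every second carbon (C2, C4, C8a, C7, C5) and ring B on C2, so rings A and C are the folded form of an aryl-capped tetraketo ester.
- Key disconnection: C4a–C5 (Claisen, closes ring A) and O1–C2 (recloses ring C). This leads back to methyl 4-(6-aryl-4-oxo-4H-pyran-2-yl)-3-oxobutanoate, in which a 4-pyranone masks the C2, C4 and C8a carbonyls.
- The precursor comes from the benzyl-protected ring B benzoate and acetylacetone dianion (triketone), acid cyclodehydration to the 2-aryl-6-methylpyranone, lateral lithiation with CO2, and malonate half-ester homologation.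
- After the folding: 7-O-methylation, Elbs oxidation at C8 (para to the 5-OH), 8-O-methylation, and hydrogenolysis of the 3'-benzyl ether.
- Ring order: ring B is carried in intact; the pyranone mask forms in step 3; ring A and then ring C of the flavone form in step 6.

Key step: step 6

Remark: the pyranone is opened with hydroxide and not with an alkoxide, because an alkoxide would open the ring to an enol ether and not to the free polyketone; methanol is still the leaving group of the Claisen closure. Compounds 1, 3 and 9 are taken as commercial.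

**Route**

Step 1
Reactants: 1 methyl 3-hydroxy-4,5-dimethoxybenzoate
Product: 2 methyl 3-(benzyloxy)-4,5-dimethoxybenzoate
Conditions: BnBr (1.1 equiv), K2CO3, DMF, 60 °C
Reagents that add atoms: benzyl bromide, BrCc1ccccc1
Why: Williamson etherification of the only free phenol should proceed cleanly, and the benzyl ether then survives every basic and mildly acidic step up to the final hydrogenolysis.

Step 2
Reactants: 2 methyl 3-(benzyloxy)-4,5-dimethoxybenzoate; 3 acetylacetone
Product: 5 1-[3-(benzyloxy)-4,5-dimethoxyphenyl]hexane-1,3,5-trione, via dilithio acetylacetone 4 (not isolated)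
Conditions: 3 (2.2 equiv), LiN(iPr)2 (4.4 equiv), THF, 0 °C; then 2, 0 °C to rt; aq. HCl
Reagents that add atoms: lithium diisopropylamide, CC(C)[N-]C(C)C.[Li+] (lithium of 4 only)
Why: Claisen-type aroylation of the acetylacetone 1,3-dianion takes place at its terminal, more basic carbon, and the second equivalent of dianion takes up the acidic proton of the triketone so that the acylation does not stall.

Step 3
Reactants: 5 1-[3-(benzyloxy)-4,5-dimethoxyphenyl]hexane-1,3,5-trione
Product: 6 2-[3-(benzyloxy)-4,5-dimethoxyphenyl]-6-methyl-4H-pyran-4-one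
Conditions: CF3CO2H, CH2Cl2 (1:4), rt
Reagents that add atoms: none
Why: Acid-catalysed cyclodehydration of a 1,3,5-triketone (enol oxygen onto the far carbonyl, then loss of water) can give only this 4-pyranone, and dilute CF3CO2H should spare the benzyl ether.

Step 4
Reactants: 6 2-[3-(benzyloxy)-4,5-dimethoxyphenyl]-6-methyl-4H-pyran-4-one
Product: 8 {6-[3-(benzyloxy)-4,5-dimethoxyphenyl]-4-oxo-4H-pyran-2-yl}acetic acid, via lateral lithio pyranone 7 (not isolated)
Conditions: LiN(SiMe3)2 (1.15 equiv), THF, −78 °C; cannulate into CO2-saturated THF, −78 °C; cold 1 M HCl, extract below 10 °C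
Reagents that add atoms: carbon dioxide, O=C=O; lithium bis(trimethylsilyl)amide, C[Si](C)(C)[N-][Si](C)(C)C.[Li+] (lithium of 7 only)
Why: Lateral lithiation–carboxylation: the 6-methyl group is vinylogously acidified by the pyranone carbonyl, its extended enolate is carboxylated at the exocyclic carbon, and inverse addition into excess CO2 prevents proton transfer from the more acidic product.

Step 5
Reactants: 8 {6-[3-(benzyloxy)-4,5-dimethoxyphenyl]-4-oxo-4H-pyran-2-yl}acetic acid; 9 potassium methyl malonate
Product: 11 methyl 4-{6-[3-(benzyloxy)-4,5-dimethoxyphenyl]-4-oxo-4H-pyran-2-yl}-3-oxobutanoate, via acyl imidazolide 10 (not isolated)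
Conditions: CDI (1.1 equiv), THF, rt; then 9 (2 equiv), MgCl2, Et3N, MeCN, rt to 40 °C; 1 M HCl
Reagents that add atoms: 1,1'-carbonyldiimidazole, O=C(n1ccnc1)n1ccnc1 (imidazolyl of 10 only)
Why: Masamune–Brooks homologation: the acyl imidazolide C-acylates the magnesium enolate of methyl malonate, and loss of CO2 from the acylmalonate gives the β-keto ester under neutral, mild conditions that should not decarboxylate the pyranylacetic unit.

Step 6
Reactants: 11 methyl 4-{6-[3-(benzyloxy)-4,5-dimethoxyphenyl]-4-oxo-4H-pyran-2-yl}-3-oxobutanoate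
Product: 14 3'-(benzyloxy)-5,7-dihydroxy-4',5'-dimethoxyflavone, via open-chain tetraketo ester 12 (not isolated), via trihydroxyphenyl diketone 13 (not isolated)
Conditions: KOH (2 M aq., 10 equiv), THF, degassed, 0 °C to rt, Ar; then HCl to pH 1; AcOH, HCl (cat.), 60 °C
Reagents that add atoms: potassium hydroxide, [OH-].[K+] (oxygen of 12)
Why: Hydroxide adds to the 4-pyranone (at the later C2 or C8a, both leading to the same chain) and β-elimination of the ring oxygen opens it to the tetraketo ester 12, held as its polyenolate in excess KOH; the C4a carbanion, now flanked by the C4 and C8a carbonyls, attacks the terminal ester carbonyl C5 and expels methoxide, and the cyclohexanetrione so formed enolises irreversibly to the phloroglucinol ring of 13. The closest known reaction type is the base-induced intramolecular Claisen cyclisation of 3,5,7-triketo esters and of pyranone-masked polyketones to acylphloroglucinols, here applied to a chain one carbonyl longer. Ring A closes by a 6-exo-trig Claisen acylation (C4a–C5), and ring C recloses on acidification by 6-exo-trig attack of an ortho hydroxyl on the C2 carbonyl followed by loss of water (O1–C2); the two ortho hydroxyls of 13 are equivalent, so only one flavone can form. No stereocenter is created. The step needs the Claisen fold to win over the aldol folds (C6 onto C4, C8 onto C2, C3 onto C7) and over ester hydrolysis: in strong base every ketone lies inside a β-diketonate and is a poor aldol acceptor, the ester is the only carbonyl with a leaving group, the β-keto ester enolate slows saponification, and aromatisation removes the Claisen product from all equilibria.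

Step 7
Reactants: 14 3'-(benzyloxy)-5,7-dihydroxy-4',5'-dimethoxyflavone
Product: 15 3'-(benzyloxy)-5-hydroxy-7,4',5'-trimethoxyflavone
Conditions: Me2SO4 (1.05 equiv), K2CO3, acetone, reflux
Reagents that add atoms: dimethyl sulfate, COS(=O)(=O)OC
Why: Selective Williamson O-methylation: the 7-OH is the more acidic and accessible phenol, while the 5-OH is held in a hydrogen bond to the C4 carbonyl and should stay free with one equivalent of reagent.

Step 8
Reactants: 15 3'-(benzyloxy)-5-hydroxy-7,4',5'-trimethoxyflavone
Product: 17 3'-(benzyloxy)-5,8-dihydroxy-7,4',5'-trimethoxyflavone, via potassium flavone 8-sulfate 16 (not isolated)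
Conditions: K2S2O8 (1.5 equiv), KOH (aq.), pyridine, 0 °C to rt; then HCl (aq.), 80 °C, Ar
Reagents that add atoms: potassium peroxodisulfate, [K+].[K+].[O-]S(=O)(=O)OOS(=O)(=O)[O-]
Why: Elbs persulfate oxidation: the 5-phenoxide attacks peroxodisulfate through its free para carbon C8, the aryl sulfate is hydrolysed by acid to the quinol, and ring B carries no free phenol that could compete.

Step 9
Reactants: 17 3'-(benzyloxy)-5,8-dihydroxy-7,4',5'-trimethoxyflavone
Product: 18 3'-(benzyloxy)-5-hydroxy-7,8,4',5'-tetramethoxyflavone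
Conditions: Me2SO4 (1.05 equiv), K2CO3, acetone, reflux, Ar
Reagents that add atoms: dimethyl sulfate, COS(=O)(=O)OC
Why: Selective Williamson O-methylation of the non-chelated 8-OH over the hydrogen-bonded 5-OH, run under argon because the quinol is sensitive to air in base.

Step 10
Reactants: 18 3'-(benzyloxy)-5-hydroxy-7,8,4',5'-tetramethoxyflavone
Product: 19 5,3'-dihydroxy-7,8,4',5'-tetramethoxyflavone
Conditions: H2 (1 atm), Pd/C (10 wt% Pd), EtOAc–MeOH, rt
Reagents that add atoms: none
Why: Catalytic hydrogenolysis cleaves the benzyl aryl ether at one atmosphere, where the conjugated C2–C3 double bond of the flavone should not be reduced if the reaction is stopped at full conversion.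

**Compound list**
1 | methyl 3-hydroxy-4,5-dimethoxybenzoate | COC(=O)c1cc(O)c(OC)c(OC)c1 | starting material
2 | methyl 3-(benzyloxy)-4,5-dimethoxybenzoate | COC(=O)c1cc(OCc2ccccc2)c(OC)c(OC)c1 | intermediate
3 | acetylacetone (pentane-2,4-dione) | CC(=O)CC(C)=O | starting material
4 | dilithio acetylacetone (dilithium penta-1,3-diene-2,4-diolate) | C=C([O-])C=C(C)[O-].[Li+].[Li+] | intermediate
5 | 1-[3-(benzyloxy)-4,5-dimethoxyphenyl]hexane-1,3,5-trione | CC(=O)CC(=O)CC(=O)c1cc(OCc2ccccc2)c(OC)c(OC)c1 | intermediate
6 | 2-[3-(benzyloxy)-4,5-dimethoxyphenyl]-6-methyl-4H-pyran-4-one | Cc1cc(=O)cc(-c2cc(OCc3ccccc3)c(OC)c(OC)c2)o1 | intermediate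
7 | 2-[3-(benzyloxy)-4,5-dimethoxyphenyl]-6-(lithiomethyl)-4H-pyran-4-one | [Li]Cc1cc(=O)cc(-c2cc(OCc3ccccc3)c(OC)c(OC)c2)o1 | intermediate
8 | {6-[3-(benzyloxy)-4,5-dimethoxyphenyl]-4-oxo-4H-pyran-2-yl}acetic acid | OC(=O)Cc1cc(=O)cc(-c2cc(OCc3ccccc3)c(OC)c(OC)c2)o1 | intermediate
9 | potassium methyl malonate | COC(=O)CC(=O)[O-].[K+] | starting material
10 | 2-[3-(benzyloxy)-4,5-dimethoxyphenyl]-6-[2-(1H-imidazol-1-yl)-2-oxoethyl]-4H-pyran-4-one | O=C(Cc1cc(=O)cc(-c2cc(OCc3ccccc3)c(OC)c(OC)c2)o1)n1ccnc1 | intermediate
11 | methyl 4-{6-[3-(benzyloxy)-4,5-dimethoxyphenyl]-4-oxo-4H-pyran-2-yl}-3-oxobutanoate | COC(=O)CC(=O)Cc1cc(=O)cc(-c2cc(OCc3ccccc3)c(OC)c(OC)c2)o1 | intermediate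
12 | methyl 9-[3-(benzyloxy)-4,5-dimethoxyphenyl]-3,5,7,9-tetraoxononanoate (present as its potassium polyenolate) | COC(=O)CC(=O)CC(=O)CC(=O)CC(=O)c1cc(OCc2ccccc2)c(OC)c(OC)c1 | intermediate
13 | 1-[3-(benzyloxy)-4,5-dimethoxyphenyl]-3-(2,4,6-trihydroxyphenyl)propane-1,3-dione | O=C(CC(=O)c1c(O)cc(O)cc1O)c1cc(OCc2ccccc2)c(OC)c(OC)c1 | intermediate
14 | 3'-(benzyloxy)-5,7-dihydroxy-4',5'-dimethoxyflavone | COc1cc(-c2cc(=O)c3c(O)cc(O)cc3o2)cc(OCc2ccccc2)c1OC | intermediate
15 | 3'-(benzyloxy)-5-hydroxy-7,4',5'-trimethoxyflavone | COc1cc(-c2cc(=O)c3c(O)cc(OC)cc3o2)cc(OCc2ccccc2)c1OC | intermediate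
16 | potassium 3'-(benzyloxy)-5-hydroxy-7,4',5'-trimethoxyflavon-8-yl sulfate | COc1cc(-c2cc(=O)c3c(O)cc(OC)c(OS(=O)(=O)[O-])c3o2)cc(OCc2ccccc2)c1OC.[K+] | intermediate
17 | 3'-(benzyloxy)-5,8-dihydroxy-7,4',5'-trimethoxyflavone | COc1cc(-c2cc(=O)c3c(O)cc(OC)c(O)c3o2)cc(OCc2ccccc2)c1OC | intermediate
18 | 3'-(benzyloxy)-5-hydroxy-7,8,4',5'-tetramethoxyflavone | COc1cc(-c2cc(=O)c3c(O)cc(OC)c(OC)c3o2)cc(OCc2ccccc2)c1OC | intermediate
19 | 5,3'-dihydroxy-7,8,4',5'-tetramethoxyflavone | COc1cc(-c2cc(=O)c3c(O)cc(OC)c(OC)c3o2)cc(O)c1OC | target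

**Step count**
Total steps: 10. Longest linear sequence: 10 steps (1 to 19).

**Steps most likely to fail**

Step 6 (Claisen folding). The terminal ester may be saponified before the C4a–C5 bond forms, the pyranone may open too slowly, or the chain may fold in an aldol mode to a resorcinol. The fallback abandons the polyketide folding for a Baker–Venkataraman-type aroylation and sets out from 2. Saponification (LiOH, THF–H2O, then HCl) should give 3-(benzyloxy)-4,5-dimethoxybenzoic acid F1, and (COCl)2 with catalytic DMF in CH2Cl2 should give 3-(benzyloxy)-4,5-dimethoxybenzoyl chloride F2. Commercial 2',4',6'-trihydroxyacetophenone is deprotonated with LiN(SiMe3)2 (4 equiv, THF, −78 °C) and C-aroylated at its methyl carbon by F2, which after acid work-up should give diketone 13, isolated in this variant. Cyclodehydration (AcOH, catalytic H2SO4, 95 °C) comes back to the route at 14.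

Step 8 (Elbs oxidation). Conversion may be low because the chelated phenoxide reacts slowly with peroxodisulfate, and the quinol may be over-oxidised to the quinone. The fallback replaces nuclear oxidation by halogenation and copper-mediated methoxylation and sets out from 15. Forcing methylation (excess Me2SO4, K2CO3, DMF, 60 °C) should give 3'-(benzyloxy)-5,7,4',5'-tetramethoxyflavone F3. Bromination with NBS (DMF, 0 °C) at C8, the most nucleophilic position of a 5,7-dialkoxyflavone, should give 3'-(benzyloxy)-8-bromo-5,7,4',5'-tetramethoxyflavone F4. Displacement with NaOMe and CuBr (DMF–MeOH, 110 °C) should give 3'-(benzyloxy)-5,7,8,4',5'-pentamethoxyflavone F5. BCl3 (CH2Cl2, −78 to 0 °C) should then cleave the peri 5-O-methyl group (chelation to the C4 carbonyl) and the benzyl ether together, coming back to the route at 19.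

Step 4 (lateral carboxylation). Proton transfer from the carboxylated product may quench unreacted lateral anion, and the vinylogous β-keto acid may decarboxylate during work-up or during activation in step 5. The fallback builds the side chain as two carbons plus one and never passes through the free acid; it sets out from 6. Lateral lithiation (LiN(SiMe3)2, 2.2 equiv, THF, −78 °C) and acylation with N-methoxy-N-methylacetamide should give 2-[3-(benzyloxy)-4,5-dimethoxyphenyl]-6-(2-oxopropyl)-4H-pyran-4-one F6. Its 1,3-dianion (LiN(iPr)2, 3 equiv, THF, −78 °C) is carboxylated at the terminal methyl carbon with dimethyl carbonate, coming back to the route at 11.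

**Further compounds**
F1 | step 6 | 3-(benzyloxy)-4,5-dimethoxybenzoic acid | OC(=O)c1cc(OCc2ccccc2)c(OC)c(OC)c1
F2 | step 6 | 3-(benzyloxy)-4,5-dimethoxybenzoyl chloride | ClC(=O)c1cc(OCc2ccccc2)c(OC)c(OC)c1
F3 | step 8 | 3'-(benzyloxy)-5,7,4',5'-tetramethoxyflavone | COc1cc(-c2cc(=O)c3c(OC)cc(OC)cc3o2)cc(OCc2ccccc2)c1OC
F4 | step 8 | 3'-(benzyloxy)-8-bromo-5,7,4',5'-tetramethoxyflavone | COc1cc(-c2cc(=O)c3c(OC)cc(OC)c(Br)c3o2)cc(OCc2ccccc2)c1OC
F5 | step 8 | 3'-(benzyloxy)-5,7,8,4',5'-pentamethoxyflavone | COc1cc(-c2cc(=O)c3c(OC)cc(OC)c(OC)c3o2)cc(OCc2ccccc2)c1OC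
F6 | step 4 | 2-[3-(benzyloxy)-4,5-dimethoxyphenyl]-6-(2-oxopropyl)-4H-pyran-4-one | CC(=O)Cc1cc(=O)cc(-c2cc(OCc3ccccc3)c(OC)c(OC)c2)o1
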